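Chain numbering: C1 (on ring A, the 3-hydroxy-5-methoxyphenyl ring) to C14 (on ring B, the 3,5-dihydroxyphenyl ring), with the E-alkene at C8=C9. The three phenols travel as benzyl ethers and are freed last with Na/NH3, which leaves the isolated alkene and the methyl ether untouched.
Key disconnection C7–C8: the primary alkyllithium ring A–(CH2)7–Li adds to the C=N carbon (C8) of the N-silyl tosylhydrazone of an (E)-7-arylhept-2-enal (alkene at C9=C10). Loss of sulfinate, then of N2 by a retro-ene shift, moves the alkene to C8=C9 (E) and removes every heteroatom of the activating group.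
Enabling feature: C8=C9 is an isolated 1,2-disubstituted alkene whose ring-B neighbour C10 is an unsubstituted CH2. C10 can therefore accept the hydrogen of an allylic diazene, and C8 can be a carbonyl-level electrophile. C7–C8 is also the midpoint of the C14 tether, so both halves are aryl-C7 units.
Ring A half: 3-bromo-5-methoxyphenol, benzylation, copper-catalysed Grignard coupling with 1,7-dibromoheptane, Finkelstein exchange. Ring B half: 3,5-bis(benzyloxy)benzyl bromide plus pent-4-enylmagnesium bromide, cross-metathesis with crotonaldehyde, hydrazone formation, N-silylation.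
Rings: both benzene rings are bought intact; no ring is formed or closed anywhere in the route.

Key step: step 8

Remark: crotonaldehyde is taken as the commercial, predominantly E material, and the sp3 centre that appears at C8 in the key-step intermediates is racemic and transient.

Step 1
Reactants: 1 3-bromo-5-methoxyphenol
Product: 2 1-(benzyloxy)-3-bromo-5-methoxybenzene
Conditions: BnBr (1.1 equiv), K2CO3, DMF, rt
Reagents that add atoms: benzyl bromide, BrCc1ccccc1
Why: Williamson ether synthesis, in which the phenoxide displaces bromide from benzyl bromide and the only acidic proton of ring A is masked before the organometallic steps.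

Step 2
Reactants: 2 1-(benzyloxy)-3-bromo-5-methoxybenzene; 3 1,7-dibromoheptane
Product: 5 1-(benzyloxy)-3-(7-bromoheptyl)-5-methoxybenzene, via arylmagnesium bromide 4 (not isolated)
Conditions: Mg, cat. I2, THF, reflux; then 3 (4 equiv), Li2CuCl4 (5 mol %), THF, 0 °C to rt
Reagents that add atoms: none
Why: Copper-catalysed Grignard–alkyl halide cross-coupling, in which the organocopper species formed from 4 substitutes one primary C–Br bond and the excess of the symmetrical dibromide suppresses double arylation.

Step 3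
Reactants: 5 1-(benzyloxy)-3-(7-bromoheptyl)-5-methoxybenzene
Product: 6 1-(benzyloxy)-3-(7-iodoheptyl)-5-methoxybenzene
Conditions: NaI (3 equiv), acetone, reflux
Reagents that add atoms: sodium iodide, [Na+].[I-]
Why: Finkelstein halide exchange, driven by precipitation of NaBr, supplies the primary iodide needed for clean iodine–lithium exchange.

Step 4
Reactants: 7 5-bromopent-1-ene; 8 3,5-bis(benzyloxy)benzyl bromide
Product: 10 1,3-bis(benzyloxy)-5-(hex-5-en-1-yl)benzene, via pent-4-enylmagnesium bromide 9 (not isolated)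
Conditions: 7, Mg, THF, rt to 40 °C; then 8, Li2CuCl4 (5 mol %), THF, −10 °C to rt
Reagents that add atoms: none
Why: Copper-catalysed Grignard cross-coupling with a reactive benzylic bromide, a standard entry to 5-alkylresorcinol ethers that leaves the terminal alkene and the benzyl ethers intact.

Step 5
Reactants: 10 1,3-bis(benzyloxy)-5-(hex-5-en-1-yl)benzene; 11 (E)-but-2-enal (crotonaldehyde)
Product: 12 (2E)-7-[3,5-bis(benzyloxy)phenyl]hept-2-enal
Conditions: 11 (5 equiv), Hoveyda–Grubbs second-generation catalyst RuCl2(H2IMes)(=CH-C6H4-2-OiPr) (3 mol %), CH2Cl2, 40 °C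
Reagents that add atoms: none
Why: Olefin cross-metathesis of a terminal alkene that homodimerises readily with an electron-poor enal, which is selective for the cross product, favours the conjugated E-enal thermodynamically and is driven by loss of propene.

Step 6
Reactants: 12 (2E)-7-[3,5-bis(benzyloxy)phenyl]hept-2-enal
Product: 13 N'-{(1E,2E)-7-[3,5-bis(benzyloxy)phenyl]hept-2-en-1-ylidene}-4-methylbenzenesulfonohydrazide
Conditions: TsNHNH2 (1.05 equiv), THF, 23 °C
Reagents that add atoms: p-toluenesulfonohydrazide, Cc1ccc(cc1)S(=O)(=O)NN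
Why: Hydrazone condensation of an aldehyde with a sulfonylhydrazide, which is fast at room temperature without acid, so the E-alkene is kept and conjugate cyclisation is limited.

Step 7
Reactants: 13 N'-{(1E,2E)-7-[3,5-bis(benzyloxy)phenyl]hept-2-en-1-ylidene}-4-methylbenzenesulfonohydrazide
Product: 14 N-(tert-butyldimethylsilyl)-N'-{(1E,2E)-7-[3,5-bis(benzyloxy)phenyl]hept-2-en-1-ylidene}-4-methylbenzenesulfonohydrazide
Conditions: TBSOTf (1.2 equiv), Et3N (1.5 equiv), THF, −78 °C
Reagents that add atoms: tert-butyldimethylsilyl trifluoromethanesulfonate, CC(C)(C)[Si](C)(C)OS(=O)(=O)C(F)(F)F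
Why: N-silylation of the acidic sulfonamide N–H with a silyl triflate and an amine base, which removes the only proton that would quench an alkyllithium.

Step 8
Reactants: 6 1-(benzyloxy)-3-(7-iodoheptyl)-5-methoxybenzene; 14 N-(tert-butyldimethylsilyl)-N'-{(1E,2E)-7-[3,5-bis(benzyloxy)phenyl]hept-2-en-1-ylidene}-4-methylbenzenesulfonohydrazide
Product: 18 1-(benzyloxy)-3-{(8E)-14-[3,5-bis(benzyloxy)phenyl]tetradec-8-en-1-yl}-5-methoxybenzene, via alkyllithium 15 (not isolated), via lithium hydrazide adduct 16 (not isolated), via allylic diazene 17 (not isolated)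
Conditions: 6 (1.3 equiv), t-BuLi (2.0 equiv relative to 6), Et2O/pentane, −78 °C; 14, THF, −78 °C; then AcOH, CF3CH2OH, −78 to 23 °C
Reagents that add atoms: none
Why: Iodine–lithium exchange converts 6 into the primary alkyllithium 15, which adds 1,2 to the azomethine carbon C8 of 14 and so forms the C7–C8 bond in the lithium hydrazide 16. Acetic acid then protonates nitrogen, removes the N-silyl group and lets p-toluenesulfinic acid leave, and the resulting allylic monoalkyl diazene 17 loses N2 in a concerted retro-ene (1,5-sigmatropic) transfer of its N–H hydrogen to C10, which shifts the double bond from C9=C10 to C8=C9. The closest known reaction type is the reductive coupling of alkyllithium reagents with N-tert-butyldimethylsilyl tosylhydrazones of α,β-unsaturated aldehydes, an allylic diazene rearrangement of the kind that also operates in the reductive transposition of enone tosylhydrazones. No ring is closed, and the only new stereocentre, C8 in 16 and 17, is formed racemic and is erased when C8 becomes sp2. The E geometry is controlled by the six-centre retro-ene transition state, in which the C1–C7 chain on C8 sits pseudo-equatorial to avoid allylic strain against the C9–C10 unit. The step needs 1,2-addition rather than 1,4-addition or deprotonation, secured by the N-silyl group (no acidic N–H, hard C=N electrophile at −78 °C), and a single alkene position, secured because the hydrogen can only be delivered intramolecularly to C10.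

Step 9
Reactants: 18 1-(benzyloxy)-3-{(8E)-14-[3,5-bis(benzyloxy)phenyl]tetradec-8-en-1-yl}-5-methoxybenzene
Product: 19 5-[(6E)-14-(3-hydroxy-5-methoxyphenyl)tetradec-6-en-1-yl]benzene-1,3-diol
Conditions: Na (excess), NH3(l)/THF, −78 °C; then solid NH4Cl
Reagents that add atoms: none
Why: Dissolving-metal hydrogenolysis of aryl benzyl ethers, in which electron transfer cleaves the three benzylic C–O bonds to phenoxides that resist further reduction, while the isolated E-alkene and the aryl methyl ether are inert without an added alcohol.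

Compound list
1 | 3-bromo-5-methoxyphenol | COc1cc(O)cc(Br)c1 | starting material
2 | 1-(benzyloxy)-3-bromo-5-methoxybenzene | COc1cc(OCc2ccccc2)cc(Br)c1 | intermediate
3 | 1,7-dibromoheptane | BrCCCCCCCBr | starting material
4 | [3-(benzyloxy)-5-methoxyphenyl]magnesium bromide | COc1cc(OCc2ccccc2)cc([Mg]Br)c1 | intermediate
5 | 1-(benzyloxy)-3-(7-bromoheptyl)-5-methoxybenzene | COc1cc(OCc2ccccc2)cc(CCCCCCCBr)c1 | intermediate
6 | 1-(benzyloxy)-3-(7-iodoheptyl)-5-methoxybenzene | COc1cc(OCc2ccccc2)cc(CCCCCCCI)c1 | intermediate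
7 | 5-bromopent-1-ene | C=CCCCBr | starting material
8 | 3,5-bis(benzyloxy)benzyl bromide | BrCc1cc(OCc2ccccc2)cc(OCc2ccccc2)c1 | starting material
9 | pent-4-enylmagnesium bromide | C=CCCC[Mg]Br | intermediate
10 | 1,3-bis(benzyloxy)-5-(hex-5-en-1-yl)benzene | C=CCCCCc1cc(OCc2ccccc2)cc(OCc2ccccc2)c1 | intermediate
11 | (E)-but-2-enal (crotonaldehyde) | C/C=C/C=O | starting material
12 | (2E)-7-[3,5-bis(benzyloxy)phenyl]hept-2-enal | O=C/C=C/CCCCc1cc(OCc2ccccc2)cc(OCc2ccccc2)c1 | intermediate
13 | N'-{(1E,2E)-7-[3,5-bis(benzyloxy)phenyl]hept-2-en-1-ylidene}-4-methylbenzenesulfonohydrazide | Cc1ccc(cc1)S(=O)(=O)N/N=C/C=C/CCCCc1cc(OCc2ccccc2)cc(OCc2ccccc2)c1 | intermediate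
14 | N-(tert-butyldimethylsilyl) derivative of 13 (silyl group on the sulfonamide nitrogen) | Cc1ccc(cc1)S(=O)(=O)N(/N=C/C=C/CCCCc1cc(OCc2ccccc2)cc(OCc2ccccc2)c1)[Si](C)(C)C(C)(C)C | intermediate
15 | {7-[3-(benzyloxy)-5-methoxyphenyl]heptyl}lithium | COc1cc(OCc2ccccc2)cc(CCCCCCC[Li])c1 | intermediate
16 | lithium hydrazide adduct, racemic at C8 (C8 bears N(Li)–N(TBS)Ts, alkene E at C9=C10) | COc1cc(OCc2ccccc2)cc(CCCCCCCC(/C=C/CCCCc2cc(OCc3ccccc3)cc(OCc3ccccc3)c2)N([Li])N([Si](C)(C)C(C)(C)C)S(=O)(=O)c2ccc(C)cc2)c1 | intermediate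
17 | allylic monoalkyl diazene, racemic at C8 (C8 bears N=NH, alkene E at C9=C10) | COc1cc(OCc2ccccc2)cc(CCCCCCCC(/C=C/CCCCc2cc(OCc3ccccc3)cc(OCc3ccccc3)c2)N=N)c1 | intermediate
18 | 1-(benzyloxy)-3-{(8E)-14-[3,5-bis(benzyloxy)phenyl]tetradec-8-en-1-yl}-5-methoxybenzene | COc1cc(OCc2ccccc2)cc(CCCCCCC/C=C/CCCCCc2cc(OCc3ccccc3)cc(OCc3ccccc3)c2)c1 | intermediate
19 | 5-[(6E)-14-(3-hydroxy-5-methoxyphenyl)tetradec-6-en-1-yl]benzene-1,3-diol | COc1cc(O)cc(CCCCCCC/C=C/CCCCCc2cc(O)cc(O)c2)c1 | target

Total step count: 9. Longest linear sequence: 6 steps (steps 4, 5, 6, 7, 8, 9, from 7 and 8 to 19).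

Steps most likely to fail

**Step 8.** The alkyllithium may act as a base instead of adding to C8. Possible sites are the γ-C–H of the hydrazone, the ring C–H between two alkoxy groups, and the benzylic O–CH2. The retro-ene step may also show too little preference for the E geometry.
The fallback sets out from 10 and 6 and comes back to the route at 19. It keeps the C7–C8 union but takes the geometry from an alkyne reduction.
- Hydroboration of 10 with 9-BBN should give B-{6-[3,5-bis(benzyloxy)phenyl]hexyl}-9-borabicyclo[3.3.1]nonane F1.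
- Oxidation of this borane in the same flask (H2O2, NaOH) should give 6-[3,5-bis(benzyloxy)phenyl]hexan-1-ol F2.
- Dess–Martin oxidation should give 6-[3,5-bis(benzyloxy)phenyl]hexanal F3.
- Ohira–Bestmann homologation (dimethyl (1-diazo-2-oxopropyl)phosphonate, K2CO3, MeOH) should give 1,3-bis(benzyloxy)-5-(hept-6-yn-1-yl)benzene F4.
- Deprotonation with n-BuLi in THF/DMPU should give {7-[3,5-bis(benzyloxy)phenyl]hept-1-yn-1-yl}lithium F5.
- Alkylation of this acetylide by 6 should give 1-(benzyloxy)-3-{14-[3,5-bis(benzyloxy)phenyl]tetradec-8-yn-1-yl}-5-methoxybenzene F6.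
- Na in NH3/THF should then reduce the alkyne to the E-alkene and cleave the three benzyl ethers in the same operation, giving 19.

**Step 6.** The unsaturated tosylhydrazone may cyclise by conjugate addition of its own nitrogen during formation or storage. The material may also degrade before or during N-silylation.
The fallback sets out from 12 and 6 and comes back at 18, avoiding any isolated hydrazone.
- The alkyllithium 15, made from 6 as in step 8, would be added to the aldehyde carbon of 12 at −78 °C. This should give racemic (5E)-14-[3-(benzyloxy)-5-methoxyphenyl]-1-[3,5-bis(benzyloxy)phenyl]tetradec-5-en-7-ol F7.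
- Mitsunobu displacement with 2-nitrobenzenesulfonylhydrazide (PPh3, diethyl azodicarboxylate, THF, −30 °C) should give the N-allylic 2-nitrobenzenesulfonylhydrazine F8.
- On warming to 23 °C this adduct loses the sulfinic acid to give the diazene 17, which loses N2 and gives 18.

**Step 2.** The electron-rich aryl Grignard reagent may substitute the primary bromide only slowly. Oxidative homocoupling or a second arylation of the dibromide may then compete.
The fallback sets out from 2 and comes back at 6. It reverses the polarity to an aryl electrophile and an alkyl nucleophile.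
- Hept-6-en-1-ol and 9-BBN (2.2 equiv) should give the doubly borylated 9-[7-(9-borabicyclo[3.3.1]nonan-9-yloxy)heptyl]-9-borabicyclo[3.3.1]nonane F9.
- B-alkyl Suzuki–Miyaura coupling of this borane with 2 (Pd(dppf)Cl2, aqueous NaOH, THF, 65 °C) should give 7-[3-(benzyloxy)-5-methoxyphenyl]heptan-1-ol F10.
- Appel iodination (I2, PPh3, imidazole, CH2Cl2) should give 6.

Further compounds
F1 | step 8 | B-{6-[3,5-bis(benzyloxy)phenyl]hexyl}-9-borabicyclo[3.3.1]nonane | C(CCCCCc1cc(OCc2ccccc2)cc(OCc2ccccc2)c1)B1C2CCCC1CCC2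
F2 | step 8 | 6-[3,5-bis(benzyloxy)phenyl]hexan-1-ol | OCCCCCCc1cc(OCc2ccccc2)cc(OCc2ccccc2)c1
F3 | step 8 | 6-[3,5-bis(benzyloxy)phenyl]hexanal | O=CCCCCCc1cc(OCc2ccccc2)cc(OCc2ccccc2)c1
F4 | step 8 | 1,3-bis(benzyloxy)-5-(hept-6-yn-1-yl)benzene | C#CCCCCCc1cc(OCc2ccccc2)cc(OCc2ccccc2)c1
F5 | step 8 | {7-[3,5-bis(benzyloxy)phenyl]hept-1-yn-1-yl}lithium | [Li]C#CCCCCCc1cc(OCc2ccccc2)cc(OCc2ccccc2)c1
F6 | step 8 | 1-(benzyloxy)-3-{14-[3,5-bis(benzyloxy)phenyl]tetradec-8-yn-1-yl}-5-methoxybenzene | COc1cc(OCc2ccccc2)cc(CCCCCCCC#CCCCCCc2cc(OCc3ccccc3)cc(OCc3ccccc3)c2)c1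
F7 | step 6 | racemic (5E)-14-[3-(benzyloxy)-5-methoxyphenyl]-1-[3,5-bis(benzyloxy)phenyl]tetradec-5-en-7-ol | COc1cc(OCc2ccccc2)cc(CCCCCCCC(O)/C=C/CCCCc2cc(OCc3ccccc3)cc(OCc3ccccc3)c2)c1
F8 | step 6 | racemic N-allylic 2-nitrobenzenesulfonylhydrazine (C8 bears N(NH2)SO2Ar, alkene E at C9=C10) | COc1cc(OCc2ccccc2)cc(CCCCCCCC(/C=C/CCCCc2cc(OCc3ccccc3)cc(OCc3ccccc3)c2)N(N)S(=O)(=O)c2ccccc2[N+](=O)[O-])c1
F9 | step 2 | 9-[7-(9-borabicyclo[3.3.1]nonan-9-yloxy)heptyl]-9-borabicyclo[3.3.1]nonane | C(CCCCCCOB1C2CCCC1CCC2)B1C2CCCC1CCC2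
F10 | step 2 | 7-[3-(benzyloxy)-5-methoxyphenyl]heptan-1-ol | COc1cc(OCc2ccccc2)cc(CCCCCCCO)c1
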